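- In a closed, stirred flask, once both portions were in, cE + cX + cD + cL stayed at the E charged. I started from this balance.

| flask | E | Z | temperature | remark | time |
|---|---|---|---|---|---|
| midnight | 0.078 M (in portions, 2) | 0.033 M | 95 °C | run made earlier; portions every 1.0 h |  |
| dusk | 0.078 M (in portions, 2) | 0.14 M | 106 °C | run made earlier; portions every 1.0 h |  |
| east | 0.078 M | 0.0600 M | 100 °C | everything together at the start | 20 h |
| south | 0.078 M (in portions, 2) | 0.195 M | 100 °C | the portions of E follow each other after 1.0 h, the first at the start | 10 h |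

| run | time / h | X / % | D / % |
|---|---|---|---|
| midnight | 0.667 | 2 | 1 |
| midnight | 2.00 | 6 | 0 |
| midnight | 4.00 | 4 | 0 |
| midnight | 5.00 | 9 | 0 |
| midnight | 8.00 | 8 | 0 |
| midnight | 10.0 | 10 | 0 |
| dusk | 0.667 | 5 | 0 |
| dusk | 2.00 | 11 | 3 |
| dusk | 4.00 | 12 | 1 |
| dusk | 5.00 | 18 | 1 |
| dusk | 8.00 | 12 | 0 |
| dusk | 10.0 | 13 | 1 |

(scatter of a reading: 1.5 percentage points)



* which one finishes higher in share of X in all that became X or D or L ("neither" within 2 percentage points) (east / south / neither)
* share of X in all that became X or D or L, east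
* share of X in all that became X or D or L, south

- Dusk, first instants: at 0.667 h, X read 5% and D read 0%. X was forming, and D could not yet be told from scatter.
- Dusk, middle: at 2.00 h, X read 11% and D read 3%. X was still climbing.
- Dusk, end: from 4.00 h on, X averaged 13.8% and D 0.750%. By the balance, 85.5% stood as E or L. I supposed L came after D, so I counted this as E.
- My reckoning: I supposed E + Z gives X and X + Z gives D. Dividing the rate of forming D by the rate of forming X from E removes cZ and time. Neglecting the loss of X to D, that left d cD / d cX ≈ ρ cX/cE. Here ρ, the selectivity factor, is the rate constant of the second step over that of the first.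
- Holding cE steady and integrating gave cD/cX = (ρ/2) cX/cE. Leaving L aside, the share of X is then 1/(1 + (ρ/2) cX/cE).
- The dusk means gave ρ = 0.678. This is a loose reading, since the mean of D lies inside the scatter of 1.5 percentage points.
- Midnight's late X averaged 7.75%. I kept ρ at its dusk value for 100 °C, an assumption. With X taken between that mean and dusk's, my estimate of the share ran from 94.8% to 97.2%. I expected east and south there and chose "neither".
- The forecast differed: south, east 9%, south 15%. Its ground was: “I assume E is eventually consumed, mostly to unseen L, so those plateaus approximate the X share.”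
- The flasks gave neither: east 95.1%, south 95.0%.

    D + Z ⇌ J + L (K = 0.271, k = 0.852 M⁻¹ h⁻¹, Ea = 91.0 kJ mol⁻¹, ΔH = 19.0 kJ mol⁻¹)
    2 Z → Q (k = 7.66 M⁻¹ h⁻¹, Ea = 81.0 kJ mol⁻¹)
    X + Z ⇌ J + D (K = 0.430, k = 0.544 M⁻¹ h⁻¹, Ea = 78.0 kJ mol⁻¹, ΔH = −90.0 kJ mol⁻¹)
    E + Z ⇌ J + X (K = 0.500, k = 1.44 M⁻¹ h⁻¹, Ea = 67.0 kJ mol⁻¹, ΔH = −9.00 kJ mol⁻¹)
    (constants at 100 °C)

- In south at 10.0 h, the relaxation half-life of E + Z ⇌ J + X by this step alone was 3.98 h, shorter than the 25.8 h of X + Z ⇌ J + D. The half-life of X by the forward rate of X + Z → J + D alone was then 11 d, long against south's 10 h, and south held E 83.8%, X 15.4% and D 0.769%.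
- With those amounts, ρ gives south 94.1%.
- A neighbour of south, charged with 0.78 M of Z, held X 17.9% and E 80.7% at 10.0 h. For that neighbour, ρ gives 93.0%. The computed share is 92.8%.

The data are simulated for substances that don't exist; noise was put on by code.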